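**Retrosynthetic overview**
1. Stenophyllol B ← global hydrogenolysis of a penta-benzyl ether ← cationic Friedel–Crafts closure of the indane five-membered ring (ring-A benzylic carbon to ring B) in a carbinol made from an eight-membered-ring aryl ketone.
2. Key disconnection: the eight-membered ring is cut at two bonds, benzofuran C-4 (ring E) to the carbon alpha to the ketone, and the ortho carbon C-2' of resorcinol ring D to the methine bearing ring C; this gives an aryl bromide (fragment B) and an acyclic ketone (fragment A), joined in one (5+3) operation.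
3. Enabling feature: the three-carbon chain of fragment A is a 1,3-ambiphile, its CH2 alpha to the ring-A aryl ketone (enolate) and its far carbon a para-hydroxybenzylic methyl ether on ring C (latent para-quinone methide); in fragment B the C-4 bromine of ring E and the free resorcinol ring D on C-3 are the matching 1,5-pair.
4. Fragment B: enantioselective rhodium-carbene C–H insertion closes the dihydrofuran and sets C-3, then C-2 is epimerised to trans; fragment A: a rhodium/BINAP 1,4-addition sets the carbon bearing ring B.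
5. Ring order: dihydrofuran, then eight-membered ring, then indane five-membered ring.

Key step: step 17

Labels: ring A = para-oxyphenyl on C-a; ring B = resorcinol ring of the indane; ring C = para-hydroxyphenyl on C-d; ring D = resorcinol ring inside the eight-membered ring; ring E = benzo ring of the benzofuran; ring F = para-oxyphenyl on benzofuran C-2. C-a = indane C-1 (ketone carbon of fragment A), C-b = indane C-2 (alpha carbon), C-c = indane C-3 (bears ring B), C-d = methine bearing ring C. CIP descriptors refer to the compound in which they are written; the SMILES are authoritative.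

Assumption: the antipodes of the chiral catalysts named in steps 8 and 15 (and of the chiral sulfide in the fallback to step 8) are taken to be the ones that give the configurations drawn; if the sense of induction is the opposite, the mirror-image catalyst is used and nothing else changes.

**Fragment B**

Step 1
Reactants: 1 5-bromobenzene-1,3-diol
Product: 3 2-bromo-4,6-dihydroxybenzaldehyde, via iminium salt 2 (not isolated)
Conditions: POCl3, DMF, MeCN, 0 to 23 °C; then H2O, 50 °C
Reagents that add atoms: N,N-dimethylformamide, CN(C)C=O; water, O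
Why: Vilsmeier–Haack formylation of a 5-substituted resorcinol should go to the carbon ortho to one hydroxyl and para to the other (next to bromine), as it does with orcinol.

Step 2
Reactants: 3 2-bromo-4,6-dihydroxybenzaldehyde
Product: 4 4-(benzyloxy)-2-bromo-6-hydroxybenzaldehyde
Conditions: BnBr (1.05 equiv), KHCO3, MeCN, 60 °C
Reagents that add atoms: benzyl bromide, BrCc1ccccc1
Why: Williamson etherification should be selective for the para hydroxyl, because the ortho hydroxyl is held in a hydrogen bond to the aldehyde and the weak base ionises only the more acidic para phenol.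

Step 3
Reactants: 4 4-(benzyloxy)-2-bromo-6-hydroxybenzaldehyde; 5 1-(benzyloxy)-4-(chloromethyl)benzene
Product: 6 4-(benzyloxy)-2-{[4-(benzyloxy)phenyl]methoxy}-6-bromobenzaldehyde
Conditions: K2CO3, KI (cat.), DMF, 60 °C
Reagents that add atoms: none
Why: Williamson etherification of the remaining chelated phenol under more forcing conditions installs the benzylic ether whose CH2 later becomes C-2 of the dihydrofuran.

Step 4
Reactants: 1 5-bromobenzene-1,3-diol
Product: 7 1-bromo-3,5-bis(prop-2-en-1-yloxy)benzene
Conditions: allyl bromide, K2CO3, acetone, reflux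
Reagents that add atoms: allyl bromide, C=CCBr
Why: double Williamson allylation masks ring D with groups that survive organolithium, hydrazine, carbene and acid steps and are later removed by zerovalent palladium without touching benzyl ethers or the aryl bromide.

Step 5
Reactants: 7 1-bromo-3,5-bis(prop-2-en-1-yloxy)benzene; 6 4-(benzyloxy)-2-{[4-(benzyloxy)phenyl]methoxy}-6-bromobenzaldehyde
Product: 9 [4-(benzyloxy)-2-{[4-(benzyloxy)phenyl]methoxy}-6-bromophenyl][3,5-bis(prop-2-en-1-yloxy)phenyl]methanol (racemic), via aryllithium 8 (not isolated)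
Conditions: n-BuLi, THF, -78 °C; then 6, -78 °C
Reagents that add atoms: none
Why: bromine–lithium exchange followed by 1,2-addition of the aryllithium to the aldehyde, which at -78 °C should be faster than exchange at the hindered bromide of 6.

Step 6
Reactants: 9 diarylmethanol from step 5
Product: 10 [4-(benzyloxy)-2-{[4-(benzyloxy)phenyl]methoxy}-6-bromophenyl][3,5-bis(prop-2-en-1-yloxy)phenyl]methanone
Conditions: Dess–Martin periodinane, CH2Cl2, 23 °C
Reagents that add atoms: none
Why: Dess–Martin oxidation of a doubly benzylic secondary alcohol to the benzophenone; allyl and benzyl ethers are inert.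

Step 7
Reactants: 10 benzophenone from step 6
Product: 11 hydrazone of 10 (E/Z mixture)
Conditions: N2H4·H2O (excess), AcOH (cat.), n-BuOH, 110 °C, argon
Reagents that add atoms: hydrazine (used as hydrate), NN
Why: hydrazone condensation, forced by heat and acid catalysis because the ketone is di-ortho-substituted; the electron-rich aryl bromide should not undergo uncatalysed displacement.

Step 8
Reactants: 11 hydrazone of 10
Product: 13 (2S,3R)-6-(benzyloxy)-2-[4-(benzyloxy)phenyl]-4-bromo-3-[3,5-bis(prop-2-en-1-yloxy)phenyl]-2,3-dihydro-1-benzofuran (2,3-cis), via diaryldiazomethane 12 (not isolated)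
Conditions: MnO2, CH2Cl2, 23 °C; filter; Rh2(R-PTAD)4 (1 mol%; dirhodium tetrakis[(R)-(1-adamantyl)(N-phthalimido)acetate]), CH2Cl2, 0 °C
Reagents that add atoms: none
Why: oxidation to the diaryldiazomethane and enantioselective intramolecular 1,5 C–H insertion of the donor/donor dirhodium carbene into the activated benzylic ether C–H, in which the chiral carboxylate catalyst sets C-3 and the kinetic product is the 2,3-cis isomer.

Step 9
Reactants: 13 cis-dihydrobenzofuran from step 8
Product: 14 (2R,3R)-6-(benzyloxy)-2-[4-(benzyloxy)phenyl]-4-bromo-3-[3,5-bis(prop-2-en-1-yloxy)phenyl]-2,3-dihydro-1-benzofuran (2,3-trans)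
Conditions: CF3CO2H, CH2Cl2 (0.02 M), 0 °C
Reagents that add atoms: none
Why: acid-mediated epimerisation at C-2 by reversible ionisation of the para-alkoxybenzylic C–O bond and reclosure should give the thermodynamically favoured trans isomer while C-3 is untouched.

Step 10
Reactants: 14 trans-dihydrobenzofuran from step 9
Product: 15 5-{(2R,3R)-6-(benzyloxy)-2-[4-(benzyloxy)phenyl]-4-bromo-2,3-dihydro-1-benzofuran-3-yl}benzene-1,3-diol (fragment B)
Conditions: Pd(PPh3)4 (5 mol%), morpholine, THF, 23 °C
Reagents that add atoms: none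
Why: Tsuji–Trost deallylation with an amine as allyl acceptor; at 23 °C ionisation of the allyl aryl ethers is much faster than oxidative addition into the hindered, electron-rich aryl bromide.

**Fragment A**

Step 11
Reactants: 16 4-[(tert-butyldimethylsilyl)oxy]benzaldehyde
Product: 17 1-{4-[(tert-butyldimethylsilyl)oxy]phenyl}prop-2-en-1-ol (racemic)
Conditions: CH2=CHMgBr, THF, 0 °C
Reagents that add atoms: vinylmagnesium bromide, C=C[Mg]Br
Why: Grignard 1,2-addition to the aldehyde; the new carbinol carbon becomes C-d, whose configuration is erased later.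

Step 12
Reactants: 17 allylic alcohol from step 11
Product: 18 tert-butyl[4-(1-methoxyprop-2-en-1-yl)phenoxy]dimethylsilane (racemic)
Conditions: NaH, MeI, THF, 0 °C
Reagents that add atoms: iodomethane, CI
Why: Williamson methylation installs the methoxy group that later serves as the leaving group for quinone methide formation.

Step 13
Reactants: 18 allylic methyl ether from step 12
Product: 20 2-{4-[(tert-butyldimethylsilyl)oxy]phenyl}-2-methoxyacetaldehyde (racemic), via ozonide 19 (not isolated)
Conditions: O3, CH2Cl2, -78 °C; then PPh3, -78 to 23 °C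
Reagents that add atoms: ozone, [O-][O+]=O
Why: ozonolysis with reductive work-up cleaves the terminal alkene to the alpha-methoxy aldehyde, the alkene reacting far faster than the silyloxy arene.

Step 14
Reactants: 21 1-[4-(benzyloxy)phenyl]ethan-1-one; 20 alpha-methoxy aldehyde from step 13
Product: 24 (2E)-1-[4-(benzyloxy)phenyl]-4-{4-[(tert-butyldimethylsilyl)oxy]phenyl}-4-methoxybut-2-en-1-one (racemic), via lithium aldolate 22 (not isolated), via mesylate 23 (not isolated)
Conditions: LiN(SiMe3)2, THF, -78 °C; then 20; then MeSO2Cl, Et3N, -78 to 23 °C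
Reagents that add atoms: none
Why: lithium enolate aldol addition followed by mesylation and E1cB elimination gives the (E)-enone.

Step 15
Reactants: 24 (E)-enone from step 14; 25 [3,5-bis(benzyloxy)phenyl]boronic acid
Product: 26 (3S)-1-[4-(benzyloxy)phenyl]-3-[3,5-bis(benzyloxy)phenyl]-4-{4-[(tert-butyldimethylsilyl)oxy]phenyl}-4-methoxybutan-1-one (both C-4 epimers)
Conditions: [Rh(OH)((R)-BINAP)]2 (1.5 mol%), 1,4-dioxane/H2O (10:1), 35 °C
Reagents that add atoms: none
Why: Hayashi–Miyaura asymmetric 1,4-addition of the arylrhodium species to the acyclic aryl enone sets C-c under catalyst control, and the racemic methoxy-bearing C-d is carried as a mixture because it is erased in step 17.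

Step 16
Reactants: 26 silyl ether from step 15
Product: 27 (3S)-1-[4-(benzyloxy)phenyl]-3-[3,5-bis(benzyloxy)phenyl]-4-(4-hydroxyphenyl)-4-methoxybutan-1-one (both C-4 epimers; fragment A)
Conditions: Bu4NF, AcOH (1:1), THF, 0 °C
Reagents that add atoms: none
Why: buffered fluoride desilylation frees the ring-C phenol without generating a free phenolate that could expel methoxide prematurely.

**Union and end game**

Step 17
Reactants: 27 fragment A; 15 fragment B
Product: 30 eight-membered-ring ketone (C-b aroyl trans to ring B on C-c; ring B trans to ring C on C-d; dihydrofuran 2,3-trans), via alpha-aryl ketone 28 (not isolated), via quinone methide 29 (not isolated)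
Conditions: Pd2(dba)3 (2.5 mol%), P(tBu)3·HBF4 (6 mol%), NaOtBu (5.2 equiv), 1,4-dioxane (0.02 M), all charged at the start, 45 °C, then 100 °C; AcOH; then DBU (0.2 equiv), THF, 23 °C
Reagents that add atoms: none
Why: Proposed new method: at 45 °C zerovalent palladium inserts into the C4–Br bond of 15 and the sodium enolate of 27 (C-b is its only enolisable position) is arylated as in a Buchwald–Hartwig ketone alpha-arylation to give 28; on warming, the ring-C phenolate expels methoxide to form para-quinone methide 29 and the ring-D resorcinolate adds through its ortho carbon C-2' to C-d (1,6-addition), the closest known reactions being the palladium-catalysed alpha-arylation of aryl alkyl ketones and the base-triggered generation of para-quinone methides from para-hydroxybenzyl ethers with C-alkylation of phenolates, here merged into a formal (5+3) annulation. The eight-membered ring closes in the 8-exo-trig mode, the quinone methide C=C staying outside the new ring. C-c is brought in from 27; C-d is set by allylic 1,3-strain in 29 (the C-c–H bond eclipses the exocyclic C=C) with ring D arriving from the face that carries its tether through C-b, which should give the anti C-c/C-d relationship; C-b, the epimerisable alpha carbon, is equilibrated by DBU to the isomer with the aroyl group trans to ring B. The step needs the arylation to precede quinone methide formation (methoxide is a poor leaving group at 45 °C, so the only intermolecular event is the site-defined oxidative addition and the later ring closure is intramolecular), C- over O-arylation (enolate reductive elimination from the P(tBu)3 complex should outrun diaryl ether formation), and ring D as the only carbon nucleophile for 29: only ring D is unmasked as a phenolate, so C-5 of ring E, which under acid would close a five-membered ring onto C-d, stays an inert benzyl ether, and of ring D only C-2' can reach C-d. Quinone methide that recloses on the enolate (cyclopropane), adds methoxide or O-alkylates a phenolate should be regenerated under the conditions, so these paths are reservoirs and not losses.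

Step 18
Reactants: 30 eight-membered-ring ketone
Product: 31 carbinol (both C-a epimers)
Conditions: NaBH4, THF/MeOH, 0 °C
Reagents that add atoms: none
Why: borohydride reduction of the aryl ketone gives the para-(benzyloxy)benzylic alcohol, whose two epimers converge on the same cation in step 19.

Step 19
Reactants: 31 carbinol
Product: 32 stenophyllol B penta-O-benzyl ether (benzyl on rings A, B twice, E and F; free hydroxyls on rings C and D)
Conditions: CF3CO2H (5 equiv), CH2Cl2, -20 to 0 °C
Reagents that add atoms: none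
Why: ionisation gives the C-a cation stabilised by the para-benzyloxy group, and Friedel–Crafts cycloalkylation by ring B (ortho to C-c, activated by both benzyloxy groups) closes the indane with ring A trans to ring E on C-b, the arene attacking the face anti to the C-b substituent, which is also the thermodynamic all-trans arrangement.

Step 20
Reactants: 32 stenophyllol B penta-O-benzyl ether
Product: 33 stenophyllol B
Conditions: H2 (1 atm), Pd/C (10 wt%), EtOAc/MeOH, 23 °C
Reagents that add atoms: none
Why: hydrogenolysis of the five aryl benzyl ethers; the target has no alkene, and aryl benzyl ethers should cleave well before the dihydrofuran benzylic C–O bond.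

**Compound list**
1 | 5-bromobenzene-1,3-diol | Oc1cc(O)cc(Br)c1 | starting material
2 | [(2-bromo-4,6-dihydroxyphenyl)methylidene]dimethyliminium chloride | C[N+](C)=Cc1c(O)cc(O)cc1Br.[Cl-] | intermediate
3 | 2-bromo-4,6-dihydroxybenzaldehyde | O=Cc1c(O)cc(O)cc1Br | intermediate
4 | 4-(benzyloxy)-2-bromo-6-hydroxybenzaldehyde | O=Cc1c(O)cc(OCc2ccccc2)cc1Br | intermediate
5 | 1-(benzyloxy)-4-(chloromethyl)benzene | ClCc1ccc(OCc2ccccc2)cc1 | starting material
6 | 4-(benzyloxy)-2-{[4-(benzyloxy)phenyl]methoxy}-6-bromobenzaldehyde | O=Cc1c(Br)cc(OCc2ccccc2)cc1OCc1ccc(OCc2ccccc2)cc1 | intermediate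
7 | 1-bromo-3,5-bis(prop-2-en-1-yloxy)benzene | C=CCOc1cc(OCC=C)cc(Br)c1 | intermediate
8 | [3,5-bis(prop-2-en-1-yloxy)phenyl]lithium | [Li]c1cc(OCC=C)cc(OCC=C)c1 | intermediate
9 | [4-(benzyloxy)-2-{[4-(benzyloxy)phenyl]methoxy}-6-bromophenyl][3,5-bis(prop-2-en-1-yloxy)phenyl]methanol (racemic) | OC(c1cc(OCC=C)cc(OCC=C)c1)c1c(Br)cc(OCc2ccccc2)cc1OCc1ccc(OCc2ccccc2)cc1 | intermediate
10 | [4-(benzyloxy)-2-{[4-(benzyloxy)phenyl]methoxy}-6-bromophenyl][3,5-bis(prop-2-en-1-yloxy)phenyl]methanone | O=C(c1cc(OCC=C)cc(OCC=C)c1)c1c(Br)cc(OCc2ccccc2)cc1OCc1ccc(OCc2ccccc2)cc1 | intermediate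
11 | hydrazone of 10 (E/Z mixture) | NN=C(c1cc(OCC=C)cc(OCC=C)c1)c1c(Br)cc(OCc2ccccc2)cc1OCc1ccc(OCc2ccccc2)cc1 | intermediate
12 | diaryldiazomethane from 11 | [N-]=[N+]=C(c1cc(OCC=C)cc(OCC=C)c1)c1c(Br)cc(OCc2ccccc2)cc1OCc1ccc(OCc2ccccc2)cc1 | intermediate
13 | (2S,3R)-6-(benzyloxy)-2-[4-(benzyloxy)phenyl]-4-bromo-3-[3,5-bis(prop-2-en-1-yloxy)phenyl]-2,3-dihydro-1-benzofuran (cis) | C=CCOc1cc(OCC=C)cc([C@@H]2c3c(cc(OCc4ccccc4)cc3Br)O[C@@H]2c2ccc(OCc3ccccc3)cc2)c1 | intermediate
14 | (2R,3R)-6-(benzyloxy)-2-[4-(benzyloxy)phenyl]-4-bromo-3-[3,5-bis(prop-2-en-1-yloxy)phenyl]-2,3-dihydro-1-benzofuran (trans) | C=CCOc1cc(OCC=C)cc([C@@H]2c3c(cc(OCc4ccccc4)cc3Br)O[C@H]2c2ccc(OCc3ccccc3)cc2)c1 | intermediate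
15 | 5-{(2R,3R)-6-(benzyloxy)-2-[4-(benzyloxy)phenyl]-4-bromo-2,3-dihydro-1-benzofuran-3-yl}benzene-1,3-diol (fragment B) | Oc1cc(O)cc([C@@H]2c3c(cc(OCc4ccccc4)cc3Br)O[C@H]2c2ccc(OCc3ccccc3)cc2)c1 | intermediate
16 | 4-[(tert-butyldimethylsilyl)oxy]benzaldehyde | O=Cc1ccc(O[Si](C)(C)C(C)(C)C)cc1 | starting material
17 | 1-{4-[(tert-butyldimethylsilyl)oxy]phenyl}prop-2-en-1-ol (racemic) | C=CC(O)c1ccc(O[Si](C)(C)C(C)(C)C)cc1 | intermediate
18 | tert-butyl[4-(1-methoxyprop-2-en-1-yl)phenoxy]dimethylsilane (racemic) | C=CC(OC)c1ccc(O[Si](C)(C)C(C)(C)C)cc1 | intermediate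
19 | 3-[(4-{[tert-butyl(dimethyl)silyl]oxy}phenyl)(methoxy)methyl]-1,2,4-trioxolane (ozonide of 18) | COC(c1ccc(O[Si](C)(C)C(C)(C)C)cc1)C1OCOO1 | intermediate
20 | 2-{4-[(tert-butyldimethylsilyl)oxy]phenyl}-2-methoxyacetaldehyde (racemic) | O=CC(OC)c1ccc(O[Si](C)(C)C(C)(C)C)cc1 | intermediate
21 | 1-[4-(benzyloxy)phenyl]ethan-1-one | CC(=O)c1ccc(OCc2ccccc2)cc1 | starting material
22 | lithium aldolate (lithium 4-[4-(benzyloxy)phenyl]-1-methoxy-4-oxo-1-{4-[(tert-butyldimethylsilyl)oxy]phenyl}butan-2-olate, diastereomer mixture) | [Li+].[O-]C(CC(=O)c1ccc(OCc2ccccc2)cc1)C(OC)c1ccc(O[Si](C)(C)C(C)(C)C)cc1 | intermediate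
23 | methanesulfonate of the aldol (diastereomer mixture) | O=C(CC(OS(C)(=O)=O)C(OC)c1ccc(O[Si](C)(C)C(C)(C)C)cc1)c1ccc(OCc2ccccc2)cc1 | intermediate
24 | (2E)-1-[4-(benzyloxy)phenyl]-4-{4-[(tert-butyldimethylsilyl)oxy]phenyl}-4-methoxybut-2-en-1-one (racemic) | O=C(/C=C/C(OC)c1ccc(O[Si](C)(C)C(C)(C)C)cc1)c1ccc(OCc2ccccc2)cc1 | intermediate
25 | [3,5-bis(benzyloxy)phenyl]boronic acid | OB(O)c1cc(OCc2ccccc2)cc(OCc2ccccc2)c1 | starting material
26 | (3S)-1-[4-(benzyloxy)phenyl]-3-[3,5-bis(benzyloxy)phenyl]-4-{4-[(tert-butyldimethylsilyl)oxy]phenyl}-4-methoxybutan-1-one (C-4 epimers) | O=C(C[C@@H](c1cc(OCc2ccccc2)cc(OCc2ccccc2)c1)C(OC)c1ccc(O[Si](C)(C)C(C)(C)C)cc1)c1ccc(OCc2ccccc2)cc1 | intermediate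
27 | (3S)-1-[4-(benzyloxy)phenyl]-3-[3,5-bis(benzyloxy)phenyl]-4-(4-hydroxyphenyl)-4-methoxybutan-1-one (C-4 epimers; fragment A) | O=C(C[C@@H](c1cc(OCc2ccccc2)cc(OCc2ccccc2)c1)C(OC)c1ccc(O)cc1)c1ccc(OCc2ccccc2)cc1 | intermediate
28 | alpha-aryl ketone: (3S)-1-[4-(benzyloxy)phenyl]-2-{(2R,3R)-6-(benzyloxy)-2-[4-(benzyloxy)phenyl]-3-(3,5-dihydroxyphenyl)-2,3-dihydro-1-benzofuran-4-yl}-3-[3,5-bis(benzyloxy)phenyl]-4-(4-hydroxyphenyl)-4-methoxybutan-1-one (C-2 and C-4 epimers; present as sodium enolate/phenolates) | O=C(c1ccc(OCc2ccccc2)cc1)C(c1cc(OCc2ccccc2)cc2O[C@@H](c3ccc(OCc4ccccc4)cc3)[C@H](c3cc(O)cc(O)c3)c12)[C@@H](c1cc(OCc2ccccc2)cc(OCc2ccccc2)c1)C(OC)c1ccc(O)cc1 | intermediate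
29 | para-quinone methide from 28 (methanol lost between C-d and the ring-C phenol) | O=C(c1ccc(OCc2ccccc2)cc1)C(c1cc(OCc2ccccc2)cc2O[C@@H](c3ccc(OCc4ccccc4)cc3)[C@H](c3cc(O)cc(O)c3)c12)[C@@H](c1cc(OCc2ccccc2)cc(OCc2ccccc2)c1)C=C1C=CC(=O)C=C1 | intermediate
30 | eight-membered-ring ketone: benzofuran C-4 and ring-D C-2' bridged by CH(CO-ring A)–CH(ring B)–CH(ring C), all three substituents mutually trans | c1ccccc1COc1ccc(cc1)C(=O)[C@@H]1[C@@H](c2cc(OCc3ccccc3)cc(OCc3ccccc3)c2)[C@H](c2ccc(O)cc2)c2c(O)cc(O)cc2[C@@H]2c3c(cc(OCc4ccccc4)cc31)O[C@H]2c1ccc(OCc2ccccc2)cc1 | intermediate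
31 | carbinol from 30 (C-a epimers) | c1ccccc1COc1ccc(cc1)C(O)[C@@H]1[C@@H](c2cc(OCc3ccccc3)cc(OCc3ccccc3)c2)[C@H](c2ccc(O)cc2)c2c(O)cc(O)cc2[C@@H]2c3c(cc(OCc4ccccc4)cc31)O[C@H]2c1ccc(OCc2ccccc2)cc1 | intermediate
32 | stenophyllol B penta-O-benzyl ether | c1ccccc1COc1ccc(cc1)[C@H]1c2c(OCc3ccccc3)cc(OCc3ccccc3)cc2[C@H]2[C@H](c3ccc(O)cc3)c3c(O)cc(O)cc3[C@@H]3c4c(cc(OCc5ccccc5)cc4[C@H]12)O[C@H]3c1ccc(OCc2ccccc2)cc1 | intermediate
33 | stenophyllol B | Oc1ccc([C@H]2c3c(O)cc(O)cc3[C@H]3[C@H](c4ccc(O)cc4)c4c(O)cc(O)cc4[C@@H]4c5c(cc(O)cc5[C@H]23)O[C@H]4c2ccc(O)cc2)cc1 | target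

**Step count and risks**
Total step count: 20. Longest linear sequence: 13 steps (steps 1, 2, 3, 5 to 10, 17 to 20).

Steps most likely to fail:

Step 17 (the step proposed as a new method). The two events may run in the wrong order, so that a quinone methide formed before arylation is alkylated intermolecularly by the resorcinolate at the wrong ring-D carbon. A phenolate oxygen may be arylated in place of the enolate carbon. The quinone methide may tautomerise to the 4-hydroxystilbene, which erases C-c, faster than the eight-membered ring closes. The fallback uses the same bond-forming reactions one at a time on protected partners and sets out from silyl ether 26 and bis-allyl ether 14. Pd2(dba)3/P(tBu)3·HBF4 with NaOtBu in toluene at 60 °C joins them by ketone alpha-arylation to the fully protected alpha-aryl ketone F1, in which neither a phenolate nor a quinone methide can form. Pd(PPh3)4/morpholine and then Bu4NF/AcOH free the three phenols to give 28, now isolated. Cs2CO3 in 1,4-dioxane at 90 °C under high dilution then generates 29 and closes the ring, and DBU equilibration brings the route back at 30.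

Step 8. The di-ortho-substituted carbene precursor may be hard to reach (sluggish condensation in step 7), and the ortho bromine may twist the carbene so that facial control is lost or the carbene is diverted to azine formation. The fallback builds the dihydrofuran by a sulfur-ylide (4+1) annulation and sets out from phenol aldehyde 4 and aryllithium 8 (2.2 equiv), which give the ortho-hydroxy diarylmethanol F2. Sodium 4-methylbenzenesulfinate in formic acid converts it into the sulfone F3. Chloride 5 and (2R,5R)-2,5-dimethylthiolane give the benzylic sulfonium chloride F4. Cs2CO3 in CH2Cl2 turns F3 into the ortho-quinone methide and F4 into the chiral sulfur ylide, whose annulation should give the trans-dihydrobenzofuran directly; this comes back to the route at 14 and makes steps 3, 5 to 7 and 9 unnecessary.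

Step 19. The C-a cation may lose the C-b proton (stilbene formation) faster than ring B closes, which scrambles C-b, and benzyl groups may migrate under acid. The fallback changes the order of events and sets out from ketone 30. H2 over Pd/C first removes the five benzyl ethers to give the octaphenol ketone F5, and NaBH4 gives the carbinol F6. In HCO2H/MeOH/H2O at 23 °C the para-hydroxybenzylic alcohol should form the ring-A para-quinone methide at low acidity, and the now free and far more nucleophilic resorcinol ring B closes the indane; this comes back to the route at 33.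

Further compounds
F1 | step 17 | (3S)-1-[4-(benzyloxy)phenyl]-2-{(2R,3R)-6-(benzyloxy)-2-[4-(benzyloxy)phenyl]-3-[3,5-bis(prop-2-en-1-yloxy)phenyl]-2,3-dihydro-1-benzofuran-4-yl}-3-[3,5-bis(benzyloxy)phenyl]-4-{4-[(tert-butyldimethylsilyl)oxy]phenyl}-4-methoxybutan-1-one (C-2 and C-4 epimers) | O=C(c1ccc(OCc2ccccc2)cc1)C(c1cc(OCc2ccccc2)cc2O[C@@H](c3ccc(OCc4ccccc4)cc3)[C@H](c3cc(OCC=C)cc(OCC=C)c3)c12)[C@@H](c1cc(OCc2ccccc2)cc(OCc2ccccc2)c1)C(OC)c1ccc(O[Si](C)(C)C(C)(C)C)cc1
F2 | step 8 | 5-(benzyloxy)-3-bromo-2-{[3,5-bis(prop-2-en-1-yloxy)phenyl](hydroxy)methyl}phenol (racemic) | OC(c1cc(OCC=C)cc(OCC=C)c1)c1c(O)cc(OCc2ccccc2)cc1Br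
F3 | step 8 | 5-(benzyloxy)-3-bromo-2-{[3,5-bis(prop-2-en-1-yloxy)phenyl](4-methylbenzenesulfonyl)methyl}phenol (racemic) | Cc1ccc(cc1)S(=O)(=O)C(c1cc(OCC=C)cc(OCC=C)c1)c1c(O)cc(OCc2ccccc2)cc1Br
F4 | step 8 | (2R,5R)-1-{[4-(benzyloxy)phenyl]methyl}-2,5-dimethylthiolan-1-ium chloride | C[C@@H]1CC[C@@H](C)[S+]1Cc1ccc(OCc2ccccc2)cc1.[Cl-]
F5 | step 19 | octaphenol ketone (30 without its five benzyl groups) | Oc1ccc(cc1)C(=O)[C@@H]1[C@@H](c2cc(O)cc(O)c2)[C@H](c2ccc(O)cc2)c2c(O)cc(O)cc2[C@@H]2c3c(cc(O)cc31)O[C@H]2c1ccc(O)cc1
F6 | step 19 | octaphenol carbinol (C-a epimers) | Oc1ccc(cc1)C(O)[C@@H]1[C@@H](c2cc(O)cc(O)c2)[C@H](c2ccc(O)cc2)c2c(O)cc(O)cc2[C@@H]2c3c(cc(O)cc31)O[C@H]2c1ccc(O)cc1
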